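## Retrosynthetic overview

- The ten-membered carbocycle is closed last, at C2–C3, by a samarium Reformatsky-type intramolecular aldol of a bromomethyl ketone onto an epoxy aldehyde; oxidation then gives the 1,3-diketone.
- The open chain comes from fragment A (butenolide aldehyde, C3–C8 and C11–C13) and fragment B (alkyl iodide, C9–C10–C1–C2), joined at C8–C9 by catalytic asymmetric alkylzinc addition; fragment C (side-chain acid) is attached by esterification.
- Fragment A: the butenolide is made by alkoxide-directed anti-carbomagnesiation and CO2 trapping of an enyne carbinol (C6 from asymmetric alkynylation); the epoxide by Shi epoxidation.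
- Fragment B comes from the Roche ester (C10); fragment C from syn-carbocupration of a ynoate.
- Ring order: butenolide, then epoxide, then the ten-membered ring.

Convention (one line): locants C1–C13 are those of the target macrocycle (C1, C3 ketones; C4–C5 epoxide; C6 lactone CH–O; C7=C11 butenolide alkene; C8 ester carbinol; C10 methyl-bearing CH; C12 lactone C=O; C13 acetoxymethyl carbon).

## Route

**Fragment A (steps 1–8)**

Step 1
Reactants: 1 1-methoxy-4-[(prop-2-yn-1-yloxy)methyl]benzene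
Product: 4 (E)-4-(4-methoxybenzyloxy)-3-methylbut-2-en-1-ol, via alkenyl(dimethyl)alane 2 (not isolated), via lithium alkenylalanate 3 (not isolated)
Conditions: Me3Al (2.5 equiv), Cp2ZrCl2 (0.2 equiv), CH2Cl2, 0 → 23 °C; n-BuLi, THF, −78 °C; (CH2O)n, −78 → 23 °C; aq. HCl
Reagents that add atoms: trimethylaluminium, C[Al](C)C; formaldehyde (as paraformaldehyde), C=O
Why: Negishi zirconium-catalysed syn-carboalumination puts CH3 on the internal and Al on the terminal alkyne carbon, and the alanate is hydroxymethylated with retention, fixing the E alkene (C3 and C6 trans).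

Step 2
Reactants: 4 (E)-4-(4-methoxybenzyloxy)-3-methylbut-2-en-1-ol
Product: 5 (E)-4-(4-methoxybenzyloxy)-3-methylbut-2-enal
Conditions: MnO2 (15 equiv), CH2Cl2, 23 °C
Reagents that add atoms: none
Why: MnO2 oxidises only the allylic alcohol and leaves the PMB ether and the alkene geometry untouched.

Step 3
Reactants: 5 (E)-4-(4-methoxybenzyloxy)-3-methylbut-2-enal; 6 tert-butyldimethyl(prop-2-yn-1-yloxy)silane
Product: 8 (2E,4R)-7-(tert-butyldimethylsilyloxy)-1-(4-methoxybenzyloxy)-2-methylhept-2-en-5-yn-4-ol, via alkynyl(methyl)zinc 7 (not isolated)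
Conditions: 6 (3 equiv), Me2Zn (3 equiv), (S,S)-ProPhenol (10 mol %), Ph3P=O (20 mol %), toluene, 0 → 4 °C; aq. NH4Cl
Reagents that add atoms: none
Why: Zinc–ProPhenol asymmetric alkynylation of an enal, in which the dinuclear zinc catalyst from the (S,S)-ligand is expected to deliver the alkynylzinc to the Si face and set C6 as R (the spatial arrangement of the target).

Step 4
Reactants: 8 (2E,4R)-7-(tert-butyldimethylsilyloxy)-1-(4-methoxybenzyloxy)-2-methylhept-2-en-5-yn-4-ol
Product: 11 (R)-3-[(tert-butyldimethylsilyloxy)methyl]-5-[(E)-3-(4-methoxybenzyloxy)-2-methylprop-1-enyl]-4-vinylfuran-2(5H)-one, via dienylmagnesium alkoxide 9 (not isolated), via bis(chloromagnesium) carboxylate 10 (not isolated)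
Conditions: CH2=CHMgCl (4 equiv), THF/cyclohexane, 65 °C; CO2 (1 atm), −20 → 0 °C; 1 M HCl, 0 °C
Reagents that add atoms: vinylmagnesium chloride, C=C[Mg]Cl; carbon dioxide, O=C=O
Why: Fallis alkoxide-directed anti-carbomagnesiation adds vinyl to C7 and leaves Mg on C11 cis to the C6 alkoxide (five-membered chelate), so carboxylation and acidification give the butenolide directly with C6 untouched.

Step 5
Reactants: 11 (R)-3-[(tert-butyldimethylsilyloxy)methyl]-5-[(E)-3-(4-methoxybenzyloxy)-2-methylprop-1-enyl]-4-vinylfuran-2(5H)-one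
Product: 12 (R)-3-(hydroxymethyl)-5-[(E)-3-(4-methoxybenzyloxy)-2-methylprop-1-enyl]-4-vinylfuran-2(5H)-one
Conditions: HF·pyridine, pyridine, THF, 0 → 23 °C
Reagents that add atoms: none
Why: Buffered fluoride cleaves the primary silyl ether without affecting the PMB ether or the base-sensitive dienyl lactone.

Step 6
Reactants: 12 (R)-3-(hydroxymethyl)-5-[(E)-3-(4-methoxybenzyloxy)-2-methylprop-1-enyl]-4-vinylfuran-2(5H)-one
Product: 13 {(R)-5-[(E)-3-(4-methoxybenzyloxy)-2-methylprop-1-enyl]-2-oxo-4-vinyl-2,5-dihydrofuran-3-yl}methyl acetate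
Conditions: Ac2O, pyridine, CH2Cl2, 0 °C
Reagents that add atoms: acetic anhydride, CC(=O)OC(C)=O
Why: Acetylation of the only free hydroxyl installs the C13 acetate early under conditions too mild to enolise the lactone.

Step 7
Reactants: 13 {(R)-5-[(E)-3-(4-methoxybenzyloxy)-2-methylprop-1-enyl]-2-oxo-4-vinyl-2,5-dihydrofuran-3-yl}methyl acetate
Product: 14 {(S)-5-[(2R,3R)-3-(4-methoxybenzyloxymethyl)-3-methyloxiran-2-yl]-2-oxo-4-vinyl-2,5-dihydrofuran-3-yl}methyl acetate
Conditions: Shi ketone (D-fructose-derived, 0.5 equiv), KHSO5 (Oxone), NaHCO3, Bu4NHSO4 (cat.), MeCN/H2O, pH 8, 0 °C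
Reagents that add atoms: potassium peroxymonosulfate, [K+].[O-]S(=O)(=O)OO
Why: Shi asymmetric epoxidation, in which the chiral dioxirane attacks only the isolated trisubstituted alkene and the D-fructose-derived ketone gives the (R,R)-type trans-epoxide, which is the C4/C5 configuration of the target (the C6 descriptor changes from R to S only because C5 gains CIP priority).

Step 8
Reactants: 14 {(S)-5-[(2R,3R)-3-(4-methoxybenzyloxymethyl)-3-methyloxiran-2-yl]-2-oxo-4-vinyl-2,5-dihydrofuran-3-yl}methyl acetate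
Product: 15 {(S)-4-formyl-5-[(2R,3R)-3-(4-methoxybenzyloxymethyl)-3-methyloxiran-2-yl]-2-oxo-2,5-dihydrofuran-3-yl}methyl acetate
Conditions: OsO4 (2 mol %), NaIO4 (4 equiv), 2,6-lutidine, dioxane/H2O, 23 °C
Reagents that add atoms: osmium tetroxide, O=[Os](=O)(=O)=O (oxygen relayed from sodium periodate, [Na+].[O-]I(=O)(=O)=O)
Why: Lemieux–Johnson cleavage, in which OsO4 dihydroxylates the terminal vinyl of the dienoate in preference to the tetrasubstituted electron-poor butenolide alkene and NaIO4 cleaves the diol to the C8 aldehyde.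

**Fragment B (steps 9–14)**

Step 9
Reactants: 16 methyl (S)-3-hydroxy-2-methylpropanoate
Product: 17 methyl (S)-3-(tert-butyldimethylsilyloxy)-2-methylpropanoate
Conditions: TBSCl, imidazole, CH2Cl2, 23 °C
Reagents that add atoms: tert-butyldimethylsilyl chloride, CC(C)(C)[Si](C)(C)Cl
Why: Silylation of the primary alcohol of the Roche ester, whose stereocentre becomes C10 with the target configuration.

Step 10
Reactants: 17 methyl (S)-3-(tert-butyldimethylsilyloxy)-2-methylpropanoate
Product: 18 (S)-3-(tert-butyldimethylsilyloxy)-2-methylpropanal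
Conditions: i-Bu2AlH (1.05 equiv), CH2Cl2, −78 °C; aq. KNaC4H4O6
Reagents that add atoms: none
Why: Low-temperature i-Bu2AlH reduction stops at the aluminium hemiacetal and gives the α-chiral aldehyde without epimerisation.

Step 11
Reactants: 18 (S)-3-(tert-butyldimethylsilyloxy)-2-methylpropanal
Product: 19 (R)-tert-butyldimethyl[(2-methylbut-3-yn-1-yl)oxy]silane
Conditions: dimethyl (1-diazo-2-oxopropyl)phosphonate, K2CO3, MeOH, 0 → 23 °C
Reagents that add atoms: dimethyl (1-diazo-2-oxopropyl)phosphonate, CC(=O)C(=[N+]=[N-])P(=O)(OC)OC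
Why: Seyferth–Gilbert homologation with the Ohira–Bestmann reagent gives the terminal alkyne (C1≡C2) under conditions that keep the α-stereocentre (descriptor change S to R is a priority change only).

Step 12
Reactants: 19 (R)-tert-butyldimethyl[(2-methylbut-3-yn-1-yl)oxy]silane
Product: 21 (R)-tert-butyldimethyl{[2-methyl-4-(trimethylsilyl)but-3-yn-1-yl]oxy}silane, via lithium acetylide 20 (not isolated)
Conditions: n-BuLi, THF, −78 °C; Me3SiCl, −78 → 0 °C
Reagents that add atoms: chlorotrimethylsilane, C[Si](C)(C)Cl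
Why: Deprotonation of the terminal alkyne and C-silylation masks C2 for the organozinc chemistry.

Step 13
Reactants: 21 (R)-tert-butyldimethyl{[2-methyl-4-(trimethylsilyl)but-3-yn-1-yl]oxy}silane
Product: 22 (R)-2-methyl-4-(trimethylsilyl)but-3-yn-1-ol
Conditions: camphorsulfonic acid (10 mol %), MeOH/CH2Cl2, 0 °C
Reagents that add atoms: none
Why: Acid-catalysed methanolysis removes the O-silyl group while the C-silyl alkyne is inert.

Step 14
Reactants: 22 (R)-2-methyl-4-(trimethylsilyl)but-3-yn-1-ol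
Product: 23 (R)-(4-iodo-3-methylbut-1-yn-1-yl)trimethylsilane
Conditions: I2, PPh3, imidazole, CH2Cl2, 0 °C
Reagents that add atoms: iodine, II
Why: Appel-type (Garegg–Samuelsson) iodination converts the primary alcohol into the iodide at a non-stereogenic carbon.

**Fragment C (steps 15–17)**

Step 15
Reactants: 6 tert-butyldimethyl(prop-2-yn-1-yloxy)silane
Product: 25 methyl 4-(tert-butyldimethylsilyloxy)but-2-ynoate, via lithium acetylide 24 (not isolated)
Conditions: n-BuLi, THF, −78 °C; ClCO2Me, −78 → −20 °C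
Reagents that add atoms: methyl chloroformate, COC(=O)Cl
Why: C-acylation of the lithium acetylide with a chloroformate gives the ynoate.

Step 16
Reactants: 25 methyl 4-(tert-butyldimethylsilyloxy)but-2-ynoate
Product: 27 methyl (Z)-4-(tert-butyldimethylsilyloxy)-3-methylbut-2-enoate, via lithium alkenylcuprate 26 (not isolated)
Conditions: MeLi (2.2 equiv), CuI (1.1 equiv), THF, −78 °C; MeOH then aq. NH4Cl at −78 °C
Reagents that add atoms: lithium dimethylcuprate, [Li+].C[Cu-]C
Why: Syn-carbocupration of the ynoate at −78 °C and cold protonation of the vinylcopper give the Z enoate (CH2O cis to the ester) under kinetic control.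

Step 17
Reactants: 27 methyl (Z)-4-(tert-butyldimethylsilyloxy)-3-methylbut-2-enoate
Product: 28 (Z)-4-(tert-butyldimethylsilyloxy)-3-methylbut-2-enoic acid
Conditions: LiOH, THF/MeOH/H2O, 0 → 23 °C; 1 M HCl to pH 4, 0 °C
Reagents that add atoms: lithium hydroxide, [Li+].[OH-]
Why: Saponification of the methyl ester, with the silyl ether preventing lactonisation of the Z hydroxy acid.

**Fragment union and end game (steps 18–26)**

Step 18
Reactants: 15 {(S)-4-formyl-5-[(2R,3R)-3-(4-methoxybenzyloxymethyl)-3-methyloxiran-2-yl]-2-oxo-2,5-dihydrofuran-3-yl}methyl acetate; 23 (R)-(4-iodo-3-methylbut-1-yn-1-yl)trimethylsilane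
Product: 30 {(S)-4-[(1S,3S)-1-hydroxy-3-methyl-5-(trimethylsilyl)pent-4-yn-1-yl]-5-[(2R,3R)-3-(4-methoxybenzyloxymethyl)-3-methyloxiran-2-yl]-2-oxo-2,5-dihydrofuran-3-yl}methyl acetate, via dialkylzinc 29 (not isolated)
Conditions: 23 (2.4 equiv), Et2Zn, CuI (0.3 mol %), 50 °C, then vacuum; (1R,2R)-C6H10(NHSO2CF3)2 (8 mol %), Ti(OiPr)4 (1.5 equiv), toluene, −20 °C, then 15; aq. HCl
Reagents that add atoms: none
Why: Knochel-type catalytic enantioselective alkylzinc addition, in which iodine–zinc exchange gives the dialkylzinc and the titanium bis-sulfonamide catalyst from the (1R,2R)-ligand transfers the alkyl group to the Si face of the aldehyde, setting C8 as S by catalyst control while esters, epoxide and lactone are inert to zinc alkyls.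

Step 19
Reactants: 30 the C8 alcohol named in step 18; 28 (Z)-4-(tert-butyldimethylsilyloxy)-3-methylbut-2-enoic acid
Product: 31 C8 (Z)-4-(tert-butyldimethylsilyloxy)-3-methylbut-2-enoate ester of 30
Conditions: 28 (1.5 equiv), EDC·HCl, DMAP (0.3 equiv), CH2Cl2, 0 → 23 °C
Reagents that add atoms: none
Why: Steglich esterification acylates the C8 alcohol without breaking a bond to the stereocentre and keeps the Z geometry, and the C13 acetate stays put because primary-to-secondary acyl transfer is uphill.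

Step 20
Reactants: 31 C8 (Z)-4-(tert-butyldimethylsilyloxy)-3-methylbut-2-enoate ester of 30
Product: 32 1-bromoalkyne from 31 (C2–Br in place of C2–SiMe3)
Conditions: N-bromosuccinimide (1.2 equiv), AgNO3 (0.2 equiv), acetone, 23 °C, dark
Reagents that add atoms: N-bromosuccinimide, O=C1CCC(=O)N1Br
Why: Silver-catalysed bromodesilylation converts the silyl alkyne directly into the 1-bromoalkyne under neutral conditions.

Step 21
Reactants: 32 1-bromoalkyne from 31
Product: 33 bromomethyl ketone (C1 ketone, C2 CH2Br)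
Conditions: XPhosAuNTf2 (5 mol %), H2O (5 equiv), ClCH2CH2Cl, 23 °C
Reagents that add atoms: water, O
Why: Gold-catalysed Markovnikov hydration of the haloalkyne places oxygen on C1 and gives the bromomethyl ketone regioselectively under neutral conditions that do not epimerise C10.

Step 22
Reactants: 33 bromomethyl ketone (C1 ketone, C2 CH2Br)
Product: 34 C3 primary epoxy alcohol (PMB removed)
Conditions: DDQ (1.5 equiv), CH2Cl2/pH 7 buffer, 0 °C
Reagents that add atoms: none
Why: Oxidative PMB cleavage with DDQ frees the C3 epoxy alcohol under buffered neutral conditions.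

Step 23
Reactants: 34 C3 primary epoxy alcohol
Product: 35 C3 epoxy aldehyde
Conditions: Dess–Martin periodinane, NaHCO3, CH2Cl2, 0 → 23 °C
Reagents that add atoms: none
Why: Dess–Martin oxidation gives the non-enolisable α,β-epoxy aldehyde without base.

Step 24
Reactants: 35 C3 epoxy aldehyde
Product: 37 ten-membered 3-hydroxy-1-ketone (C3 epimers), via samarium enolate 36 (not isolated)
Conditions: SmI2 (0.1 M in THF, 2.2 equiv) added over 2 h to 35 (2 mM in THF), −78 °C; aq. NH4Cl
Reagents that add atoms: none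
Why: Samarium-mediated intramolecular Reformatsky (aldol-type) macrocyclisation, in which two-electron reduction of the C–Br bond gives a trivalent samarium enolate that adds to the C3 aldehyde at high dilution and closes the ring through C2–C3; the new C3 carbinol centre is inconsequential because it is oxidised next.

Step 25
Reactants: 37 ten-membered 3-hydroxy-1-ketone (C3 epimers)
Product: 38 O-tert-butyldimethylsilyl ether of the target (1,3-diketone)
Conditions: Dess–Martin periodinane, NaHCO3, CH2Cl2, 0 → 23 °C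
Reagents that add atoms: none
Why: Dess–Martin oxidation of the β-hydroxy ketone gives the 1,3-diketone and removes the C3 stereocentre.

Step 26
Reactants: 38 O-tert-butyldimethylsilyl ether of the target
Product: 39 target CNP0295642.1
Conditions: HF·pyridine, pyridine, THF, 0 °C
Reagents that add atoms: none
Why: Buffered HF·pyridine removes the last silyl ether without opening the epoxide or the lactone.

## Compound list

1 | 1-methoxy-4-[(prop-2-yn-1-yloxy)methyl]benzene | C#CCOCc1ccc(OC)cc1 | starting material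
2 | dimethyl[(E)-3-(4-methoxybenzyloxy)-2-methylprop-1-enyl]alane | C[Al](C)/C=C(\C)COCc1ccc(OC)cc1 | intermediate
3 | lithium butyl(dimethyl)[(E)-3-(4-methoxybenzyloxy)-2-methylprop-1-enyl]aluminate | [Li+].CCCC[Al-](C)(C)/C=C(\C)COCc1ccc(OC)cc1 | intermediate
4 | (E)-4-(4-methoxybenzyloxy)-3-methylbut-2-en-1-ol | OC/C=C(\C)COCc1ccc(OC)cc1 | intermediate
5 | (E)-4-(4-methoxybenzyloxy)-3-methylbut-2-enal | O=C/C=C(\C)COCc1ccc(OC)cc1 | intermediate
6 | tert-butyldimethyl(prop-2-yn-1-yloxy)silane | C#CCO[Si](C)(C)C(C)(C)C | starting material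
7 | [3-(tert-butyldimethylsilyloxy)prop-1-ynyl](methyl)zinc | C[Zn]C#CCO[Si](C)(C)C(C)(C)C | intermediate
8 | (2E,4R)-7-(tert-butyldimethylsilyloxy)-1-(4-methoxybenzyloxy)-2-methylhept-2-en-5-yn-4-ol | COc1ccc(COC/C(C)=C/[C@@H](O)C#CCO[Si](C)(C)C(C)(C)C)cc1 | intermediate
9 | chloromagnesium alkoxide of the dienylmagnesium chloride (vinyl on C7, MgCl on C11 cis to C6) | COc1ccc(COC/C(C)=C/[C@@H](O[Mg]Cl)\C(C=C)=C(/[Mg]Cl)CO[Si](C)(C)C(C)(C)C)cc1 | intermediate
10 | bis(chloromagnesium) salt of the C11 carboxylic acid / C6 alkoxide | COc1ccc(COC/C(C)=C/[C@@H](O[Mg]Cl)\C(C=C)=C(/C(=O)O[Mg]Cl)CO[Si](C)(C)C(C)(C)C)cc1 | intermediate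
11 | (R)-3-[(tert-butyldimethylsilyloxy)methyl]-5-[(E)-3-(4-methoxybenzyloxy)-2-methylprop-1-enyl]-4-vinylfuran-2(5H)-one | COc1ccc(COC/C(C)=C/[C@H]2OC(=O)C(CO[Si](C)(C)C(C)(C)C)=C2C=C)cc1 | intermediate
12 | (R)-3-(hydroxymethyl)-5-[(E)-3-(4-methoxybenzyloxy)-2-methylprop-1-enyl]-4-vinylfuran-2(5H)-one | COc1ccc(COC/C(C)=C/[C@H]2OC(=O)C(CO)=C2C=C)cc1 | intermediate
13 | {(R)-5-[(E)-3-(4-methoxybenzyloxy)-2-methylprop-1-enyl]-2-oxo-4-vinyl-2,5-dihydrofuran-3-yl}methyl acetate | COc1ccc(COC/C(C)=C/[C@H]2OC(=O)C(COC(C)=O)=C2C=C)cc1 | intermediate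
14 | {(S)-5-[(2R,3R)-3-(4-methoxybenzyloxymethyl)-3-methyloxiran-2-yl]-2-oxo-4-vinyl-2,5-dihydrofuran-3-yl}methyl acetate | COc1ccc(COC[C@@]3(C)O[C@@H]3[C@H]2OC(=O)C(COC(C)=O)=C2C=C)cc1 | intermediate
15 | {(S)-4-formyl-5-[(2R,3R)-3-(4-methoxybenzyloxymethyl)-3-methyloxiran-2-yl]-2-oxo-2,5-dihydrofuran-3-yl}methyl acetate | COc1ccc(COC[C@@]3(C)O[C@@H]3[C@H]2OC(=O)C(COC(C)=O)=C2C=O)cc1 | intermediate
16 | methyl (S)-3-hydroxy-2-methylpropanoate | COC(=O)[C@@H](C)CO | starting material
17 | methyl (S)-3-(tert-butyldimethylsilyloxy)-2-methylpropanoate | COC(=O)[C@@H](C)CO[Si](C)(C)C(C)(C)C | intermediate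
18 | (S)-3-(tert-butyldimethylsilyloxy)-2-methylpropanal | O=C[C@@H](C)CO[Si](C)(C)C(C)(C)C | intermediate
19 | (R)-tert-butyldimethyl[(2-methylbut-3-yn-1-yl)oxy]silane | C#C[C@@H](C)CO[Si](C)(C)C(C)(C)C | intermediate
20 | lithium acetylide of 19 | [Li]C#C[C@@H](C)CO[Si](C)(C)C(C)(C)C | intermediate
21 | (R)-tert-butyldimethyl{[2-methyl-4-(trimethylsilyl)but-3-yn-1-yl]oxy}silane | C[Si](C)(C)C#C[C@@H](C)CO[Si](C)(C)C(C)(C)C | intermediate
22 | (R)-2-methyl-4-(trimethylsilyl)but-3-yn-1-ol | C[Si](C)(C)C#C[C@@H](C)CO | intermediate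
23 | (R)-(4-iodo-3-methylbut-1-yn-1-yl)trimethylsilane | C[Si](C)(C)C#C[C@@H](C)CI | intermediate
24 | lithium acetylide of 6 | [Li]C#CCO[Si](C)(C)C(C)(C)C | intermediate
25 | methyl 4-(tert-butyldimethylsilyloxy)but-2-ynoate | COC(=O)C#CCO[Si](C)(C)C(C)(C)C | intermediate
26 | lithium methyl[(Z)-alkenyl]cuprate from syn-addition to 25 (Cu on C2, cis to the new CH3) | [Li+].COC(=O)/C([Cu-]C)=C(/C)CO[Si](C)(C)C(C)(C)C | intermediate
27 | methyl (Z)-4-(tert-butyldimethylsilyloxy)-3-methylbut-2-enoate | COC(=O)/C=C(/C)CO[Si](C)(C)C(C)(C)C | intermediate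
28 | (Z)-4-(tert-butyldimethylsilyloxy)-3-methylbut-2-enoic acid | OC(=O)/C=C(/C)CO[Si](C)(C)C(C)(C)C | intermediate
29 | bis[(R)-2-methyl-4-(trimethylsilyl)but-3-yn-1-yl]zinc | C[Si](C)(C)C#C[C@@H](C)C[Zn]C[C@H](C)C#C[Si](C)(C)C | intermediate
30 | {(S)-4-[(1S,3S)-1-hydroxy-3-methyl-5-(trimethylsilyl)pent-4-yn-1-yl]-5-[(2R,3R)-3-(4-methoxybenzyloxymethyl)-3-methyloxiran-2-yl]-2-oxo-2,5-dihydrofuran-3-yl}methyl acetate | COc1ccc(COC[C@@]3(C)O[C@@H]3[C@H]2OC(=O)C(COC(C)=O)=C2[C@@H](O)C[C@H](C)C#C[Si](C)(C)C)cc1 | intermediate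
31 | C8 (Z)-4-(tert-butyldimethylsilyloxy)-3-methylbut-2-enoate ester of 30 | COc1ccc(COC[C@@]3(C)O[C@@H]3[C@H]2OC(=O)C(COC(C)=O)=C2[C@@H](OC(=O)/C=C(/C)CO[Si](C)(C)C(C)(C)C)C[C@H](C)C#C[Si](C)(C)C)cc1 | intermediate
32 | 1-bromoalkyne from 31 (C2–Br) | COc1ccc(COC[C@@]3(C)O[C@@H]3[C@H]2OC(=O)C(COC(C)=O)=C2[C@@H](OC(=O)/C=C(/C)CO[Si](C)(C)C(C)(C)C)C[C@H](C)C#CBr)cc1 | intermediate
33 | bromomethyl ketone (C1 ketone, C2 CH2Br), C3 O-PMB | COc1ccc(COC[C@@]3(C)O[C@@H]3[C@H]2OC(=O)C(COC(C)=O)=C2[C@@H](OC(=O)/C=C(/C)CO[Si](C)(C)C(C)(C)C)C[C@H](C)C(=O)CBr)cc1 | intermediate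
34 | bromomethyl ketone with free C3 epoxy alcohol | OC[C@@]3(C)O[C@@H]3[C@H]2OC(=O)C(COC(C)=O)=C2[C@@H](OC(=O)/C=C(/C)CO[Si](C)(C)C(C)(C)C)C[C@H](C)C(=O)CBr | intermediate
35 | bromomethyl ketone with C3 epoxy aldehyde | O=C[C@@]3(C)O[C@@H]3[C@H]2OC(=O)C(COC(C)=O)=C2[C@@H](OC(=O)/C=C(/C)CO[Si](C)(C)C(C)(C)C)C[C@H](C)C(=O)CBr | intermediate
36 | trivalent samarium enolate of 35 (C1–O–SmI2, C1=C2H2) | O=C[C@@]3(C)O[C@@H]3[C@H]2OC(=O)C(COC(C)=O)=C2[C@@H](OC(=O)/C=C(/C)CO[Si](C)(C)C(C)(C)C)C[C@H](C)C(=C)O[Sm](I)I | intermediate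
37 | ten-membered 3-hydroxy-1-ketone (C3 epimers), side chain O-TBS | CC(=O)OCC1=C2[C@@H](OC(=O)/C=C(/C)CO[Si](C)(C)C(C)(C)C)C[C@H](C)C(=O)CC(O)[C@@]3(C)O[C@@H]3[C@H]2OC1=O | intermediate
38 | O-tert-butyldimethylsilyl ether of the target (1,3-diketone) | CC(=O)OCC1=C2[C@@H](OC(=O)/C=C(/C)CO[Si](C)(C)C(C)(C)C)C[C@H](C)C(=O)CC(=O)[C@@]3(C)O[C@@H]3[C@H]2OC1=O | intermediate
39 | CNP0295642.1, (4S,5R,6S,8S,10S) | CC(=O)OCC1=C2[C@@H](OC(=O)/C=C(/C)CO)C[C@H](C)C(=O)CC(=O)[C@@]3(C)O[C@@H]3[C@H]2OC1=O | target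

## Step count and risks

Total step count: 26. Longest linear sequence: 17 (steps 1–8, then 18–26). Fragment B takes 6 steps (9–14) and fragment C takes 3 steps (15–17).

The three steps most likely to fail:

**Step 24 (samarium macrocyclisation).** SmI2 may instead reduce the epoxy aldehyde, the allylic acetate or the γ-acyloxy butenolide, or give oligomers. The fallback closes the same bond by alkynyl–chromium addition and sets out from bromoalkyne 32. DDQ (CH2Cl2/pH 7 buffer) gives the bromoalkynyl epoxy alcohol F1, and Dess–Martin oxidation gives the bromoalkynyl epoxy aldehyde F2. A Nozaki–Hiyama–Kishi alkynylation (CrCl2, NiCl2 cat., THF, 2 mM) closes the ring as the cyclic propargylic alcohol F3; the ten-membered cycloalkyne will be strained. Dess–Martin oxidation gives the cyclic ynone F4, and gold-catalysed conjugate hydration (Ph3PAuNTf2, H2O, dioxane) puts oxygen on C1 and returns the route at diketone 38.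

**Step 18 (asymmetric alkylzinc addition).** Aldehyde 15 is very electrophilic and sensitive, and catalyst control at C8 may be incomplete. The fallback sets out from iodide 23 and aldehyde 15. Iodine–lithium exchange (t-BuLi, Et2O, −78 °C), transmetalation with CeCl3 and addition at −78 °C give the C8-epimeric alcohol mixture F5. Dess–Martin oxidation gives the C8 ketone F6. Reduction with (R)-Me-CBS and catecholborane (toluene, −78 °C), which treats the butenolide carbon as the large group, sets C8 as S and returns the route at alcohol 30.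

**Step 4 (anti-carbomagnesiation and carboxylation).** The alkenylmagnesium 9 may eliminate the neighbouring silyloxide to an allene, the regiochemistry may be eroded by the second ether oxygen, or the heated Grignard step may fail on this enyne. The fallback builds the same vinyl butenolide by enyne metathesis and sets out from enal 5. ProPhenol alkynylation with trimethylsilylacetylene (same ligand, same facial sense) gives the silylated enyne carbinol F7, and K2CO3/MeOH gives the terminal enyne carbinol F8. Esterification with 2-[(tert-butyldimethylsilyloxy)methyl]acrylic acid (EDC·HCl, DMAP) gives the acrylate ester F9. Ring-closing enyne metathesis (second-generation Grubbs catalyst, ethene 1 atm, toluene, 80 °C) forms the C7=C11 ring alkene and the C8 vinyl group and returns the route at lactone 11.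

## Further compounds

F1 | step 24 | bromoalkynyl epoxy alcohol (32 without PMB) | OC[C@@]3(C)O[C@@H]3[C@H]2OC(=O)C(COC(C)=O)=C2[C@@H](OC(=O)/C=C(/C)CO[Si](C)(C)C(C)(C)C)C[C@H](C)C#CBr
F2 | step 24 | bromoalkynyl epoxy aldehyde | O=C[C@@]3(C)O[C@@H]3[C@H]2OC(=O)C(COC(C)=O)=C2[C@@H](OC(=O)/C=C(/C)CO[Si](C)(C)C(C)(C)C)C[C@H](C)C#CBr
F3 | step 24 | cyclic propargylic alcohol (C1≡C2, C3–OH epimers) | CC(=O)OCC1=C2[C@@H](OC(=O)/C=C(/C)CO[Si](C)(C)C(C)(C)C)C[C@H](C)C#CC(O)[C@@]3(C)O[C@@H]3[C@H]2OC1=O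
F4 | step 24 | cyclic ynone (C1≡C2, C3 ketone) | CC(=O)OCC1=C2[C@@H](OC(=O)/C=C(/C)CO[Si](C)(C)C(C)(C)C)C[C@H](C)C#CC(=O)[C@@]3(C)O[C@@H]3[C@H]2OC1=O
F5 | step 18 | C8-epimeric alcohol mixture (30 and its C8 epimer) | COc1ccc(COC[C@@]3(C)O[C@@H]3[C@H]2OC(=O)C(COC(C)=O)=C2C(O)C[C@H](C)C#C[Si](C)(C)C)cc1
F6 | step 18 | C8 ketone | COc1ccc(COC[C@@]3(C)O[C@@H]3[C@H]2OC(=O)C(COC(C)=O)=C2C(=O)C[C@H](C)C#C[Si](C)(C)C)cc1
F7 | step 4 | (R,E)-6-(4-methoxybenzyloxy)-5-methyl-1-(trimethylsilyl)hex-4-en-1-yn-3-ol | COc1ccc(COC/C(C)=C/[C@@H](O)C#C[Si](C)(C)C)cc1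
F8 | step 4 | (R,E)-6-(4-methoxybenzyloxy)-5-methylhex-4-en-1-yn-3-ol | COc1ccc(COC/C(C)=C/[C@@H](O)C#C)cc1
F9 | step 4 | (R,E)-6-(4-methoxybenzyloxy)-5-methylhex-4-en-1-yn-3-yl 2-[(tert-butyldimethylsilyloxy)methyl]acrylate | COc1ccc(COC/C(C)=C/[C@@H](OC(=O)C(=C)CO[Si](C)(C)C(C)(C)C)C#C)cc1
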